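## Structural features

The target is an ent-halimane: a 1(10)-octalin in which ring A (C1–C5, C10) and ring B (C5–C10) share the C5–C10 bond, with a five-carbon chain on C9 that ends in an (E)-trisubstituted allylic acetate. Its four stereocentres form two vicinal pairs. C4 (quaternary, methyl α, methoxycarbonyl β) stands next to C5 (H β), and C8 (methyl C17 α) stands next to quaternary C9 (methyl C20 α, chain carbon C11 β). The pairs are separated by the sp2 carbon C10, so one pair cannot simply be relayed to the other across a saturated ring fusion. The allylic acetate is the fragile group (ionisation, hydrolysis, E/Z drift), the 1(10)-alkene can migrate towards the 5(10)-position under acid or on hydrogenation catalysts, and H-5 is allylic. The C4 ester is neopentyl, has no α-hydrogen and is robust. The real difficulty is quaternary C9, flanked by tertiary C8 and the fully substituted alkene carbon C10, in the right sense relative to C5. The feature used is that, with C11 written as a carboxyl, C9–C11 and the allyl unit C6–C7–C8 become a Claisen system as soon as an ester oxygen joins C11 to C6. Because C9 and C6 are already linked through C10–C5 of ring A, that ester is a six-membered lactone, and its rearrangement makes C8–C9, closes ring B and leaves C11 as the handle for the chain.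

## Logic of the disconnections

27 ⇒ 24 (through 26 and 25). The O–acyl bond and the C13=C14 double bond are cut. The allylic acetate is the most sensitive function, so it is made last, from a stable methyl ketone, by two-carbon olefination, ester reduction and acetylation. The demand is E-selective olefination of a methyl ketone and reduction of the new conjugated ester without touching the hindered C4 ester.

24 ⇒ 22 (through 23). The C11–C12 bond is cut as a C11=C12 alkene. C11 is the carbon that the key step delivers, so the three-carbon ketone unit is attached to it by carbonyl olefination. The ring alkene C6=C7 left by the key step is saturated together with the enone C=C. The demand is olefination of a neopentyl aldehyde and a hydrogenation that spares the trisubstituted 1(10)-alkene.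

22 ⇒ 20. This is a change of oxidation level at C11 (aldehyde from acid). It requires partial reduction of a hindered acid derivative in the presence of the C4 ester.

20 ⇒ 17 (key disconnection). The C8–C9 bond is cut and the C6–O bond is re-formed, which opens ring B and gives a ring-A-fused six-membered lactone with a (Z)-propenyl group on C6. One carbinol centre (C6) and one alkene geometry then stand for the two stereocentres C8 and C9 and for ring B. The forward step needs enolisation at C9 only, a boat array, H-6 cis to H-5, and the Z geometry.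

17 ⇒ 14 (through 16). The alkene is traced to an alkyne and the lactone C11–O bond is cut. The alkyne survives acid and base and carries no geometry, so the Z-alkene and its acid-labile allylic C–O bond appear only once the lactone ring is closed. The demands are lactonisation that leaves the C4 ester alone and a semi-hydrogenation that stops at the alkene.

14 ⇒ 12 (through 13). The C6 carbinol is traced to the ketone and further to the carbinol of either configuration. A closed aldol transition state of the cyclic enolate should favour the anti adduct, which corresponds to the trans-lactone and hence to the wrong C9 after rearrangement. The centre is therefore set by catalyst-controlled reduction, which must not epimerise C5.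

12 ⇒ 8 + 9. The C9–C10 bond is cut. The three-carbon unit C9/C11/C20 is joined to an sp2 carbon of ring A whose position fixes the 1(10)-alkene. The demand is cross-coupling at a hindered alkenyl triflate and α-protonation of the product dienolate.

8 ⇒ 5 (through 6). The C10–O triflate is traced to the ketone. The forward step needs kinetic enolisation towards C1 and a protected C6 hydroxyl.

5 ⇒ 3 + 2 and a methyl nucleophile. The C4–CH3 and C5–C6 bonds are cut. Both form in one flask by conjugate addition and enolate trapping, so the C4/C5 pair comes from achiral pieces and the C4 ester is present from the start. The demand is catalyst control at C4 and addition at C5 anti to the ester.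

2 ⇒ 1. Oxidation level only.

## Other disconnections considered

Alternative 1: The cut is through C2–C3 and C4–C5 of ring A. In the forward sense the ring-B diene 7-ethenyl-1,4-dioxaspiro[4.5]dec-7-ene A2 and methacrolein A3 combine in a [4+2] cycloaddition under a chiral oxazaborolidinium Lewis acid to give the exo adduct A1, with the 1(10)-alkene already in place.
- In its favour: one catalytic, enantioselective step sets quaternary C4 and C5 together and delivers the bicycle from two small achiral compounds.
- Against it here: C8 and C9 are left for later. C9 in A1 is a methylene between the masked C8 carbonyl and C10 and must be alkylated twice, and the C8 carbonyl must become a methyl group by olefination and hydrogenation. Both centres then rest on substrate control, next to a β,γ-alkene that can slip into conjugation with the C8 ketone. The regiochemistry also depends on the ring terminus of A2 outweighing the internal substituent.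
- Comparison: for the C4/C5 pair this alternative is the better plan, since the chosen route relies on a diastereoselective enolate trapping. For the C8/C9 pair the chosen route is stronger, because one sigmatropic event transfers configuration to both centres. Mechanistically it is catalyst control in a concerted cycloaddition against a substrate-locked rearrangement. The step counts should be about equal.

Alternative 2: The cut is the C9–C10 bond, with C20 traced to a methylidene carbon. In the forward sense zerovalent palladium inserts into the enol triflate A5, the alkenylpalladium adds 6-exo to the 1,1-disubstituted alkene, and a hydride donor reduces the neopentyl palladium species to give A4.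
- In its favour: ring B and quaternary C9 form in one catalytic step. C20 costs nothing. C8 arrives in an acyclic fragment of known configuration. C11 and C12 are already present in A4, so the end game is shorter than in the chosen plan; on that point it is the better route.
- Against it here: C9 is set only by 1,2-induction from C8 in the carbopalladation, with no geometric lock. The neopentyl palladium intermediate has no β-hydrogen and can add to the new 1(10)-alkene before it is reduced. Ring A of A5 still needs the C4/C5 pair and a C5 side chain, so that problem is the same as in the chosen plan (equal).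
- Comparison: it is structurally more convergent, it is equal on ring-A chemistry, and it is weaker on the control of C9.

Alternative 3: The cut is the C4–C5 bond, with C1–O re-formed as a lactone. In the forward sense the silyl ketene acetal of the α-methoxycarbonyl δ-lactone A7 rearranges [3,3] through a boat to the acid ester A6.
- In its favour: it is the same reaction type as the chosen key step. The malonate-type lactone enolises under very mild conditions. C4 and C5 are both set by transfer from a single allylic carbinol. The ring-B ketone A8 that carries C8 and C9 should be available by conjugate methylation and allylation of a simple enone. On C4/C5 control and on ease of enolisation it is the better plan.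
- Against it here: the ester-substituted ketene acetal is electron-poor and should rearrange more slowly. The new bond joins a fully substituted carbon to a ring carbon next to quaternary C9. The carboxyl ends on C19, where the target has a methyl group, so an acid must be taken down to a methyl in the presence of the C18 ester, and the allyl group must still be turned into the five-carbon chain.
- Comparison: in the chosen plan the carboxyl carbon becomes C11, a carbon the target needs, so nothing is removed afterwards and the route after the key step is shorter. The mechanism and its boat geometry are the same in both.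

Key step: step 10

Remark on the chemistry: halimane numbering is used for atom labels in all compounds (C18 is the ester carbon on C4, C17 and C20 are the methyls on C8 and C9, C11–C16 the chain), and 3 is taken as a catalogue compound. The configurations of 17 and 20 were checked against the boat transition state and against the target and agree. C9 of 17 is carried as both epimers because it is erased on enolisation.

## Route

Step 1
Reactants: 1 but-2-yn-1-ol
Product: 2 but-2-ynal
Conditions: MnO2 (activated, excess), CH2Cl2, rt
Reagents that add atoms: none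
Why: Oxidation of a propargylic alcohol with MnO2 stops at the aldehyde; the volatile ynal is kept as a dried, titrated solution.

Step 2
Reactants: 3 methyl 3-oxocyclohex-1-ene-1-carboxylate, 2 but-2-ynal
Product: 5 methyl (1S,2S)-2-[(1RS)-1-hydroxybut-2-yn-1-yl]-1-methyl-3-oxocyclohexane-1-carboxylate, via methylzinc enolate 4 (not isolated)
Conditions: Me2Zn (3 equiv), (CuOTf)2·C6H6 (2.5 mol%), chiral sulfonate-bearing imidazolinium salt (NHC precursor, 5 mol%), Et2O, −30 → 0 °C; then 2, −78 → −40 °C; aq. NH4Cl
Reagents that add atoms: dimethylzinc C[Zn]C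
Why: Copper-catalysed asymmetric conjugate addition of a dialkylzinc to the cyclic γ-keto ester sets quaternary C4 (ligand enantiomer chosen for the S centre), and zinc enolate 4 then adds to the ynal (tandem conjugate addition–aldol). The aldehyde should approach C5 anti to the pseudoaxial methoxycarbonyl group, which has the smaller A value, so that C6 ends trans to the ester. C6 is not controlled and need not be, because it is reset in steps 6 and 7.

Step 3
Reactants: 5 methyl (1S,2S)-2-[(1RS)-1-hydroxybut-2-yn-1-yl]-1-methyl-3-oxocyclohexane-1-carboxylate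
Product: 6 methyl (1S,2S)-1-methyl-3-oxo-2-[(1RS)-1-(triethylsilyloxy)but-2-yn-1-yl]cyclohexane-1-carboxylate
Conditions: Et3SiCl, imidazole, DMF, 0 °C → rt
Reagents that add atoms: chlorotriethylsilane CC[Si](Cl)(CC)CC
Why: Standard silylation of a secondary alcohol; the ether blocks retro-aldol cleavage and alkoxide chemistry in the two base-mediated steps that follow.

Step 4
Reactants: 6 methyl (1S,2S)-1-methyl-3-oxo-2-[(1RS)-1-(triethylsilyloxy)but-2-yn-1-yl]cyclohexane-1-carboxylate
Product: 8 methyl (1S,2S)-1-methyl-2-[(1RS)-1-(triethylsilyloxy)but-2-yn-1-yl]-3-(trifluoromethanesulfonyloxy)cyclohex-3-ene-1-carboxylate, via lithium enolate 7 (not isolated)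
Conditions: LiN(i-Pr)2, THF, −78 °C; then PhNTf2, −78 → 0 °C
Reagents that add atoms: N-phenylbis(trifluoromethanesulfonimide) O=S(=O)(N(c1ccccc1)S(=O)(=O)C(F)(F)F)C(F)(F)F
Why: Kinetic deprotonation takes the unhindered C1 methylene and not the tertiary H-5 next to quaternary C4, and O-triflation of enolate 7 fixes the 1(10) double bond (enol triflate synthesis). The C4 ester has no α-hydrogen.

Step 5
Reactants: 8 methyl (1S,2S)-1-methyl-2-[(1RS)-1-(triethylsilyloxy)but-2-yn-1-yl]-3-(trifluoromethanesulfonyloxy)cyclohex-3-ene-1-carboxylate, 9 tert-butyl propanoate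
Product: 12 methyl (1S,2S)-3-[(2RS)-1-tert-butoxy-1-oxopropan-2-yl]-2-[(1RS)-1-hydroxybut-2-yn-1-yl]-1-methylcyclohex-3-ene-1-carboxylate, via lithium ester enolate 10 (not isolated), via triethylsilyl ether 11 (not isolated)
Conditions: 9, LiN(SiMe3)2, PhMe, −10 °C; then 8, Pd(OAc)2 (3 mol%), 2-(dicyclohexylphosphino)-2′-(N,N-dimethylamino)biphenyl (6 mol%), rt; then 1 M HCl, THF, rt
Reagents that add atoms: none
Why: Palladium-catalysed α-alkenylation of an ester enolate (Buchwald–Hartwig enolate coupling) joins C9 to C10 at the position fixed by the triflate. The coupled ester is deprotonated in the flask to its dienolate and protonated at C9 on acidic work-up, so the 1(10)-alkene stays out of conjugation; both C9 epimers form, which is harmless. Dilute acid then removes the silyl group from 11.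

Step 6
Reactants: 12 methyl (1S,2S)-3-[(2RS)-1-tert-butoxy-1-oxopropan-2-yl]-2-[(1RS)-1-hydroxybut-2-yn-1-yl]-1-methylcyclohex-3-ene-1-carboxylate
Product: 13 methyl (1S,2S)-2-(but-2-ynoyl)-3-[(2RS)-1-tert-butoxy-1-oxopropan-2-yl]-1-methylcyclohex-3-ene-1-carboxylate
Conditions: Dess–Martin periodinane, NaHCO3, CH2Cl2, 0 °C → rt
Reagents that add atoms: none
Why: Dess–Martin oxidation under buffered, non-basic conditions converts both C6 epimers into one ynone and should leave the acidic H-5 untouched.

Step 7
Reactants: 13 methyl (1S,2S)-2-(but-2-ynoyl)-3-[(2RS)-1-tert-butoxy-1-oxopropan-2-yl]-1-methylcyclohex-3-ene-1-carboxylate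
Product: 14 methyl (1S,2S)-3-[(2RS)-1-tert-butoxy-1-oxopropan-2-yl]-2-[(1S)-1-hydroxybut-2-yn-1-yl]-1-methylcyclohex-3-ene-1-carboxylate
Conditions: (S)-2-methyl-CBS-oxazaborolidine (0.5 equiv), catecholborane, CH2Cl2, −78 °C
Reagents that add atoms: none
Why: Corey–Bakshi–Shibata reduction: with propynyl as the small group the catalyst should deliver hydride to the face that gives (6S). This is also the Felkin–Anh face if quaternary C4 acts as the large group, so catalyst and substrate should reinforce each other. Low temperature and the absence of base protect C5.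

Step 8
Reactants: 14 methyl (1S,2S)-3-[(2RS)-1-tert-butoxy-1-oxopropan-2-yl]-2-[(1S)-1-hydroxybut-2-yn-1-yl]-1-methylcyclohex-3-ene-1-carboxylate
Product: 16 methyl (1S,4RS,8S,8aS)-4,8-dimethyl-3-oxo-1-(prop-1-yn-1-yl)-3,4,6,7,8,8a-hexahydro-1H-isochromene-8-carboxylate, via hydroxy acid 15 (not isolated)
Conditions: CF3CO2H/CH2Cl2 (1:4), 0 °C → rt; then PhMe, 60 °C
Reagents that add atoms: none
Why: Acidolysis of the tert-butyl ester and acid-catalysed lactonisation of hydroxy acid 15 close the six-membered lactone with retention at C6. A propargylic C–O bond does not ionise under these conditions, which is why the alkyne is still in place. The hindered C4 methyl ester should not transesterify.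

Step 9
Reactants: 16 methyl (1S,4RS,8S,8aS)-4,8-dimethyl-3-oxo-1-(prop-1-yn-1-yl)-3,4,6,7,8,8a-hexahydro-1H-isochromene-8-carboxylate
Product: 17 methyl (1R,4RS,8S,8aS)-4,8-dimethyl-3-oxo-1-[(1Z)-prop-1-en-1-yl]-3,4,6,7,8,8a-hexahydro-1H-isochromene-8-carboxylate
Conditions: H2 (1 atm), Pd/CaCO3 poisoned with Pb(OAc)2 (Lindlar catalyst), quinoline, EtOAc, rt
Reagents that add atoms: none
Why: Lindlar semi-hydrogenation adds H2 syn to the alkyne and gives the (Z)-propenyl group. Stopped after one equivalent, the poisoned catalyst should leave the trisubstituted 1(10)-alkene and the allylic lactone C–O bond alone.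

Step 10
Reactants: 17 methyl (1R,4RS,8S,8aS)-4,8-dimethyl-3-oxo-1-[(1Z)-prop-1-en-1-yl]-3,4,6,7,8,8a-hexahydro-1H-isochromene-8-carboxylate
Product: 20 (1S,2R,4aS,5S)-5-(methoxycarbonyl)-1,2,5-trimethyl-1,2,4a,5,6,7-hexahydronaphthalene-1-carboxylic acid, via silyl ketene acetal 18 (not isolated), via trimethylsilyl ester 19 (not isolated)
Conditions: Me3SiCl/Et3N, then LiN(SiMe3)2, THF, −78 °C → rt; PhMe, 105 °C; then 1 M HCl, THF, rt
Reagents that add atoms: none
Why: LiN(SiMe3)2 removes the doubly activated H-9 and Me3SiCl traps the dienolate on oxygen as the cyclic silyl ketene acetal 18, whose geometry is fixed by the lactone ring. On heating, 18 undergoes a suprafacial [3,3] shift across C9=C11–O–C6–C7=C8, the known Ireland–Claisen ring contraction of alkenyl lactones to cycloalkene carboxylic acids. Because C9 and C6 are tied by the two-atom C10–C5 link, the six reacting atoms can reach only a boat (bicyclo[2.2.2]octane-like) array, and ring B closes as a cyclohexene through the new sigmatropic C8–C9 bond while the lactone C6–O bond breaks. C9 is controlled by C6: the new bond forms on the face of the allyl unit from which oxygen leaves, so H-6 cis to H-5 places C11 β and C20 α. C8 is controlled by the alkene geometry: the Z methyl lies on the inner side of the boat and ends α, cis to C20. The step needs deprotonation at C9 only, which the β,γ position of the 1(10)-alkene secures, and an inert C4 ester, which has no α-hydrogen. Aqueous acid hydrolyses silyl ester 19 to acid 20.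

Step 11
Reactants: 20 (1S,2R,4aS,5S)-5-(methoxycarbonyl)-1,2,5-trimethyl-1,2,4a,5,6,7-hexahydronaphthalene-1-carboxylic acid
Product: 22 methyl (1S,5S,6R,8aS)-5-formyl-1,5,6-trimethyl-1,2,3,5,6,8a-hexahydronaphthalene-1-carboxylate, via acid chloride 21 (not isolated)
Conditions: (COCl)2, DMF (cat.), CH2Cl2, 0 °C → rt; then LiAlH(Ot-Bu)3, THF, −78 °C
Reagents that add atoms: none
Why: The hindered acid is activated as its chloride and reduced with the bulky hydride at −78 °C, which should stop at the aldehyde and spare the C4 ester (Brown partial reduction of acid chlorides). C9 has no hydrogen, so neither ketene formation nor epimerisation is possible.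

Step 12
Reactants: 22 methyl (1S,5S,6R,8aS)-5-formyl-1,5,6-trimethyl-1,2,3,5,6,8a-hexahydronaphthalene-1-carboxylate
Product: 23 methyl (1S,5S,6R,8aS)-1,5,6-trimethyl-5-[(1E)-3-oxobut-1-en-1-yl]-1,2,3,5,6,8a-hexahydronaphthalene-1-carboxylate
Conditions: (MeO)2P(O)CH2C(O)CH3, NaH, THF, 0 → 50 °C
Reagents that add atoms: dimethyl (2-oxopropyl)phosphonate CC(=O)CP(=O)(OC)OC
Why: Horner–Wadsworth–Emmons olefination with a β-ketophosphonate gives the (E)-enone; the aldehyde cannot enolise, so only steric hindrance opposes the addition.

Step 13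
Reactants: 23 methyl (1S,5S,6R,8aS)-1,5,6-trimethyl-5-[(1E)-3-oxobut-1-en-1-yl]-1,2,3,5,6,8a-hexahydronaphthalene-1-carboxylate
Product: 24 methyl (1S,5S,6R,8aS)-1,5,6-trimethyl-5-(3-oxobutyl)-1,2,3,5,6,7,8,8a-octahydronaphthalene-1-carboxylate
Conditions: H2 (3 atm), RhCl(PPh3)3 (10 mol%), PhH/EtOH (1:1), rt
Reagents that add atoms: none
Why: RhCl(PPh3)3 hydrogenates disubstituted alkenes, including the C=C of disubstituted enones, far faster than trisubstituted ones. C6=C7 and C11=C12 should therefore be saturated in one operation while the hindered 1(10)-alkene and the ketone remain; no stereocentre is created.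

Step 14
Reactants: 24 methyl (1S,5S,6R,8aS)-1,5,6-trimethyl-5-(3-oxobutyl)-1,2,3,5,6,7,8,8a-octahydronaphthalene-1-carboxylate
Product: 25 methyl (1S,5S,6R,8aS)-5-[(3E)-5-ethoxy-3-methyl-5-oxopent-3-en-1-yl]-1,5,6-trimethyl-1,2,3,5,6,7,8,8a-octahydronaphthalene-1-carboxylate
Conditions: (EtO)2P(O)CH2CO2Et, NaH, THF, 0 °C → reflux
Reagents that add atoms: triethyl phosphonoacetate CCOC(=O)CP(=O)(OCC)OCC
Why: Horner–Wadsworth–Emmons olefination of the methyl ketone should give mainly the (E)-enoate, with the larger C12 chain trans to the ester; the minor (Z) isomer is to be removed by chromatography.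

Step 15
Reactants: 25 methyl (1S,5S,6R,8aS)-5-[(3E)-5-ethoxy-3-methyl-5-oxopent-3-en-1-yl]-1,5,6-trimethyl-1,2,3,5,6,7,8,8a-octahydronaphthalene-1-carboxylate
Product: 26 methyl (1S,5S,6R,8aS)-5-[(3E)-5-hydroxy-3-methylpent-3-en-1-yl]-1,5,6-trimethyl-1,2,3,5,6,7,8,8a-octahydronaphthalene-1-carboxylate
Conditions: i-Bu2AlH (2.2 equiv), CH2Cl2, −78 °C; aq. potassium sodium tartrate work-up
Reagents that add atoms: none
Why: i-Bu2AlH reduces the unhindered conjugated ethyl ester to the allylic alcohol at −78 °C (1,2-reduction), whereas the neopentyl C4 methyl ester on a quaternary carbon should react much more slowly.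

Step 16
Reactants: 26 methyl (1S,5S,6R,8aS)-5-[(3E)-5-hydroxy-3-methylpent-3-en-1-yl]-1,5,6-trimethyl-1,2,3,5,6,7,8,8a-octahydronaphthalene-1-carboxylate
Product: 27 methyl (1S,5S,6R,8aS)-5-[(3E)-5-acetoxy-3-methylpent-3-en-1-yl]-1,5,6-trimethyl-1,2,3,5,6,7,8,8a-octahydronaphthalene-1-carboxylate (methyl 15-acetoxy-ent-halima-1(10),13E-dien-18-oate)
Conditions: Ac2O, pyridine, DMAP (cat.), CH2Cl2, 0 °C → rt
Reagents that add atoms: acetic anhydride CC(=O)OC(C)=O
Why: Acylation of the primary allylic alcohol under nucleophilic catalysis; the mild base avoids allylic ionisation.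

## Compound list

1 | but-2-yn-1-ol | CC#CCO | starting material
2 | but-2-ynal | CC#CC=O | intermediate
3 | methyl 3-oxocyclohex-1-ene-1-carboxylate | COC(=O)C1=CC(=O)CCC1 | starting material
4 | methyl (1S)-1-methyl-3-[(methylzincio)oxy]cyclohex-2-ene-1-carboxylate (methylzinc enolate) | COC(=O)[C@@]1(C)CCCC(O[Zn]C)=C1 | intermediate (not isolated)
5 | methyl (1S,2S)-2-[(1RS)-1-hydroxybut-2-yn-1-yl]-1-methyl-3-oxocyclohexane-1-carboxylate (C6 epimers) | COC(=O)[C@@]1(C)CCCC(=O)[C@@H]1C(O)C#CC | intermediate
6 | methyl (1S,2S)-1-methyl-3-oxo-2-[(1RS)-1-(triethylsilyloxy)but-2-yn-1-yl]cyclohexane-1-carboxylate | COC(=O)[C@@]1(C)CCCC(=O)[C@@H]1C(O[Si](CC)(CC)CC)C#CC | intermediate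
7 | lithium enolate of 6 (C10–OLi, C1=C10) | COC(=O)[C@@]1(C)CCC=C(O[Li])[C@@H]1C(O[Si](CC)(CC)CC)C#CC | intermediate (not isolated)
8 | methyl (1S,2S)-1-methyl-2-[(1RS)-1-(triethylsilyloxy)but-2-yn-1-yl]-3-(trifluoromethanesulfonyloxy)cyclohex-3-ene-1-carboxylate | COC(=O)[C@@]1(C)CCC=C(OS(=O)(=O)C(F)(F)F)[C@@H]1C(O[Si](CC)(CC)CC)C#CC | intermediate
9 | tert-butyl propanoate | CCC(=O)OC(C)(C)C | starting material
10 | lithium enolate of tert-butyl propanoate | CC=C(O[Li])OC(C)(C)C | intermediate (not isolated)
11 | methyl (1S,2S)-3-[(2RS)-1-tert-butoxy-1-oxopropan-2-yl]-1-methyl-2-[(1RS)-1-(triethylsilyloxy)but-2-yn-1-yl]cyclohex-3-ene-1-carboxylate | COC(=O)[C@@]1(C)CCC=C(C(C)C(=O)OC(C)(C)C)[C@@H]1C(O[Si](CC)(CC)CC)C#CC | intermediate (not isolated)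
12 | methyl (1S,2S)-3-[(2RS)-1-tert-butoxy-1-oxopropan-2-yl]-2-[(1RS)-1-hydroxybut-2-yn-1-yl]-1-methylcyclohex-3-ene-1-carboxylate | COC(=O)[C@@]1(C)CCC=C(C(C)C(=O)OC(C)(C)C)[C@@H]1C(O)C#CC | intermediate
13 | methyl (1S,2S)-2-(but-2-ynoyl)-3-[(2RS)-1-tert-butoxy-1-oxopropan-2-yl]-1-methylcyclohex-3-ene-1-carboxylate | COC(=O)[C@@]1(C)CCC=C(C(C)C(=O)OC(C)(C)C)[C@@H]1C(=O)C#CC | intermediate
14 | methyl (1S,2S)-3-[(2RS)-1-tert-butoxy-1-oxopropan-2-yl]-2-[(1S)-1-hydroxybut-2-yn-1-yl]-1-methylcyclohex-3-ene-1-carboxylate | COC(=O)[C@@]1(C)CCC=C(C(C)C(=O)OC(C)(C)C)[C@@H]1[C@H](O)C#CC | intermediate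
15 | (2RS)-2-[(5S,6S)-6-[(1S)-1-hydroxybut-2-yn-1-yl]-5-(methoxycarbonyl)-5-methylcyclohex-1-en-1-yl]propanoic acid | COC(=O)[C@@]1(C)CCC=C(C(C)C(O)=O)[C@@H]1[C@H](O)C#CC | intermediate (not isolated)
16 | methyl (1S,4RS,8S,8aS)-4,8-dimethyl-3-oxo-1-(prop-1-yn-1-yl)-3,4,6,7,8,8a-hexahydro-1H-isochromene-8-carboxylate | COC(=O)[C@@]1(C)CCC=C2[C@@H]1[C@@H](C#CC)OC(=O)C2C | intermediate
17 | methyl (1R,4RS,8S,8aS)-4,8-dimethyl-3-oxo-1-[(1Z)-prop-1-en-1-yl]-3,4,6,7,8,8a-hexahydro-1H-isochromene-8-carboxylate (key-step precursor; C9 of halimane numbering as both epimers) | COC(=O)[C@@]1(C)CCC=C2[C@@H]1[C@@H](/C=C\C)OC(=O)C2C | intermediate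
18 | methyl (1R,8S,8aS)-4,8-dimethyl-1-[(1Z)-prop-1-en-1-yl]-3-(trimethylsilyloxy)-6,7,8,8a-tetrahydro-1H-isochromene-8-carboxylate (silyl ketene acetal) | COC(=O)[C@@]1(C)CCC=C2[C@@H]1[C@@H](/C=C\C)OC(O[Si](C)(C)C)=C2C | intermediate (not isolated)
19 | trimethylsilyl ester of 20 | COC(=O)[C@@]1(C)CCC=C2[C@@H]1C=C[C@@H](C)[C@]2(C)C(=O)O[Si](C)(C)C | intermediate (not isolated)
20 | (1S,2R,4aS,5S)-5-(methoxycarbonyl)-1,2,5-trimethyl-1,2,4a,5,6,7-hexahydronaphthalene-1-carboxylic acid (key-step product; C11 acid with 1(10)- and 6(7)-alkenes) | COC(=O)[C@@]1(C)CCC=C2[C@@H]1C=C[C@@H](C)[C@]2(C)C(O)=O | intermediate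
21 | methyl (1S,5S,6R,8aS)-5-(chlorocarbonyl)-1,5,6-trimethyl-1,2,3,5,6,8a-hexahydronaphthalene-1-carboxylate | COC(=O)[C@@]1(C)CCC=C2[C@@H]1C=C[C@@H](C)[C@]2(C)C(Cl)=O | intermediate (not isolated)
22 | methyl (1S,5S,6R,8aS)-5-formyl-1,5,6-trimethyl-1,2,3,5,6,8a-hexahydronaphthalene-1-carboxylate | COC(=O)[C@@]1(C)CCC=C2[C@@H]1C=C[C@@H](C)[C@]2(C)C=O | intermediate
23 | methyl (1S,5S,6R,8aS)-1,5,6-trimethyl-5-[(1E)-3-oxobut-1-en-1-yl]-1,2,3,5,6,8a-hexahydronaphthalene-1-carboxylate | COC(=O)[C@@]1(C)CCC=C2[C@@H]1C=C[C@@H](C)[C@]2(C)/C=C/C(C)=O | intermediate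
24 | methyl (1S,5S,6R,8aS)-1,5,6-trimethyl-5-(3-oxobutyl)-1,2,3,5,6,7,8,8a-octahydronaphthalene-1-carboxylate | COC(=O)[C@@]1(C)CCC=C2[C@@H]1CC[C@@H](C)[C@]2(C)CCC(C)=O | intermediate
25 | methyl (1S,5S,6R,8aS)-5-[(3E)-5-ethoxy-3-methyl-5-oxopent-3-en-1-yl]-1,5,6-trimethyl-1,2,3,5,6,7,8,8a-octahydronaphthalene-1-carboxylate | COC(=O)[C@@]1(C)CCC=C2[C@@H]1CC[C@@H](C)[C@]2(C)CC/C(C)=C/C(=O)OCC | intermediate
26 | methyl (1S,5S,6R,8aS)-5-[(3E)-5-hydroxy-3-methylpent-3-en-1-yl]-1,5,6-trimethyl-1,2,3,5,6,7,8,8a-octahydronaphthalene-1-carboxylate | COC(=O)[C@@]1(C)CCC=C2[C@@H]1CC[C@@H](C)[C@]2(C)CC/C(C)=C/CO | intermediate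
27 | methyl (1S,5S,6R,8aS)-5-[(3E)-5-acetoxy-3-methylpent-3-en-1-yl]-1,5,6-trimethyl-1,2,3,5,6,7,8,8a-octahydronaphthalene-1-carboxylate | COC(=O)[C@@]1(C)CCC=C2[C@@H]1CC[C@@H](C)[C@]2(C)CC/C(C)=C/COC(C)=O | target

## Step count and least certain steps

Total: 16 steps. Longest linear sequence: 16 steps (1 to 27); counted from 3 it is 15 steps.

**Step 10 (key step).** The most likely failure is a rearrangement too slow to outrun decomposition or desilylation of the ketene acetal. The boat places both C5 and the (Z)-methyl C17 on the inner positions of the allyl unit, which raises the barrier, and the conjugated silyl ketene acetal may not survive the temperature that is then needed. The fallback forms the same bond by an ionic ring closure instead of a sigmatropic one. It sets out from 14. Lindlar semi-hydrogenation gives methyl (1S,2S)-3-[(2RS)-1-tert-butoxy-1-oxopropan-2-yl]-2-[(1R,2Z)-1-hydroxybut-2-en-1-yl]-1-methylcyclohex-3-ene-1-carboxylate F1. Diethyl chlorophosphate and pyridine convert it into the allylic diethyl phosphate F2. KN(SiMe3)2 in THF at −78 °C → 0 °C generates the ester dienolate, which should close ring B by intramolecular SN2′ alkylation at C8 to give 1-tert-butyl 5-methyl (1S,2R,4aS,5S)-1,2,5-trimethyl-1,2,4a,5,6,7-hexahydronaphthalene-1,5-dicarboxylate F3. CF3CO2H then frees the acid, and the route is rejoined at 20. In this mode the lactone no longer locks C9, so the selectivity would rest on a syn course of the displacement and separation of isomers may be needed.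

**Step 2.** Two things may go wrong: poor facial selectivity at C5, because methyl and methoxycarbonyl on C4 differ little in size, and copper-mediated methyl transfer to the ynal while excess dimethylzinc is present. The fallback separates the two events. It sets out from 4, which is trapped with Me3SiOTf as methyl (1S)-1-methyl-3-(trimethylsilyloxy)cyclohex-2-ene-1-carboxylate F4 and freed from zinc and copper. A Mukaiyama aldol addition of F4 to 2 with BF3·OEt2 in CH2Cl2 at −78 °C then gives 5, where the route is rejoined. The Lewis acid-bound aldehyde in an open transition state is the bulkier electrophile and should discriminate better between the two faces.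

**Step 5.** Oxidative addition and coupling at the C10 triflate may be slow because C10 is flanked by the fully substituted C5 side. Self-condensation of the ester enolate and S–O cleavage of the triflate could then compete. The fallback reverses the polarity of the coupling. It sets out from 8. Miyaura borylation (B2pin2, PdCl2(PPh3)2, PPh3, KOPh, PhMe, 50 °C) gives methyl (1S,2S)-1-methyl-3-(4,4,5,5-tetramethyl-1,3,2-dioxaborolan-2-yl)-2-[(1RS)-1-(triethylsilyloxy)but-2-yn-1-yl]cyclohex-3-ene-1-carboxylate F5. Suzuki coupling of F5 with tert-butyl 2-bromopropanoate (Ni(PPh3)4, K3PO4, PhMe) gives 11, which is desilylated as in step 5.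

**Step 7.** Epimerisation at C5, or migration of the 1(10)-alkene into conjugation, may occur in ynone 13, because H-5 is both α to the ynone carbonyl and allylic. Catalyst control may also be incomplete if the substrate preference turns out to oppose it. The fallback avoids the ynone. It sets out from 12, whose C6 epimers are separated; the (6S) epimer is 14. The (6R) epimer is inverted by Mitsunobu esterification (4-nitrobenzoic acid, PPh3, DIAD, THF) to methyl (1S,2S)-3-[(2RS)-1-tert-butoxy-1-oxopropan-2-yl]-1-methyl-2-[(1S)-1-(4-nitrobenzoyloxy)but-2-yn-1-yl]cyclohex-3-ene-1-carboxylate F6. Methanolysis (K2CO3, MeOH) gives 14, where the route is rejoined.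

**Step 13.** Hydrogenation of the hindered ring alkene C6=C7 or of the neopentyl enone may be incomplete, and prolonged exposure to the metal hydride may move the 1(10)-alkene. The fallback uses two reductions that involve no hydrogenation catalyst. It sets out from 23. Conjugate reduction with [(Ph3P)CuH]6 in wet benzene gives methyl (1S,5S,6R,8aS)-1,5,6-trimethyl-5-(3-oxobutyl)-1,2,3,5,6,8a-hexahydronaphthalene-1-carboxylate F7. Diimide (2-nitrobenzenesulfonylhydrazide, Et3N, CH2Cl2) then reduces the cis-disubstituted C6=C7 and gives 24.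

## Further compounds

F1 | step 10 | methyl (1S,2S)-3-[(2RS)-1-tert-butoxy-1-oxopropan-2-yl]-2-[(1R,2Z)-1-hydroxybut-2-en-1-yl]-1-methylcyclohex-3-ene-1-carboxylate | COC(=O)[C@@]1(C)CCC=C(C(C)C(=O)OC(C)(C)C)[C@@H]1[C@H](O)/C=C\C
F2 | step 10 | methyl (1S,2S)-3-[(2RS)-1-tert-butoxy-1-oxopropan-2-yl]-2-[(1R,2Z)-1-(diethoxyphosphoryloxy)but-2-en-1-yl]-1-methylcyclohex-3-ene-1-carboxylate | COC(=O)[C@@]1(C)CCC=C(C(C)C(=O)OC(C)(C)C)[C@@H]1[C@H](OP(=O)(OCC)OCC)/C=C\C
F3 | step 10 | 1-tert-butyl 5-methyl (1S,2R,4aS,5S)-1,2,5-trimethyl-1,2,4a,5,6,7-hexahydronaphthalene-1,5-dicarboxylate | COC(=O)[C@@]1(C)CCC=C2[C@@H]1C=C[C@@H](C)[C@]2(C)C(=O)OC(C)(C)C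
F4 | step 2 | methyl (1S)-1-methyl-3-(trimethylsilyloxy)cyclohex-2-ene-1-carboxylate | COC(=O)[C@@]1(C)CCCC(O[Si](C)(C)C)=C1
F5 | step 5 | methyl (1S,2S)-1-methyl-3-(4,4,5,5-tetramethyl-1,3,2-dioxaborolan-2-yl)-2-[(1RS)-1-(triethylsilyloxy)but-2-yn-1-yl]cyclohex-3-ene-1-carboxylate | COC(=O)[C@@]1(C)CCC=C(B2OC(C)(C)C(C)(C)O2)[C@@H]1C(O[Si](CC)(CC)CC)C#CC
F6 | step 7 | methyl (1S,2S)-3-[(2RS)-1-tert-butoxy-1-oxopropan-2-yl]-1-methyl-2-[(1S)-1-(4-nitrobenzoyloxy)but-2-yn-1-yl]cyclohex-3-ene-1-carboxylate | COC(=O)[C@@]1(C)CCC=C(C(C)C(=O)OC(C)(C)C)[C@@H]1[C@H](OC(=O)c1ccc(cc1)[N+](=O)[O-])C#CC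
F7 | step 13 | methyl (1S,5S,6R,8aS)-1,5,6-trimethyl-5-(3-oxobutyl)-1,2,3,5,6,8a-hexahydronaphthalene-1-carboxylate | COC(=O)[C@@]1(C)CCC=C2[C@@H]1C=C[C@@H](C)[C@]2(C)CCC(C)=O
A1 | alternative 1 | (4a′S,5′S)-5′-methyl-3′,4′,4a′,5′,6′,7′-hexahydro-1′H-spiro[1,3-dioxolane-2,2′-naphthalene]-5′-carbaldehyde | O=C[C@@]1(C)CCC=C2[C@@H]1CCC3(C2)OCCO3
A2 | alternative 1 | 7-ethenyl-1,4-dioxaspiro[4.5]dec-7-ene | C=CC1=CCCC2(C1)OCCO2
A3 | alternative 1 | methacrolein (2-methylprop-2-enal) | CC(=C)C=O
A4 | alternative 2 | methyl ent-12-(tert-butyldimethylsilyloxy)-13,14,15,16-tetranorhalim-1(10)-en-18-oate | COC(=O)[C@@]1(C)CCC=C2[C@@H]1CC[C@@H](C)[C@]2(C)CCO[Si](C)(C)C(C)(C)C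
A5 | alternative 2 | methyl (1S,2R)-2-[(3R)-6-(tert-butyldimethylsilyloxy)-3-methyl-4-methylidenehexyl]-1-methyl-3-(trifluoromethanesulfonyloxy)cyclohex-3-ene-1-carboxylate | COC(=O)[C@@]1(C)CCC=C(OS(=O)(=O)C(F)(F)F)[C@@H]1CC[C@@H](C)C(=C)CCO[Si](C)(C)C(C)(C)C
A6 | alternative 3 | ent-18-methoxy-18-oxo-14,15,16-trinorhalima-1(10),12-dien-19-oic acid | COC(=O)[C@@]1(C(O)=O)CCC=C2[C@@H]1CC[C@@H](C)[C@]2(C)CC=C
A7 | alternative 3 | methyl (3RS,6S)-6-[(5R,6S)-5,6-dimethyl-6-(prop-2-en-1-yl)cyclohex-1-en-1-yl]-2-oxooxane-3-carboxylate | COC(=O)C1CC[C@H](OC1=O)C2=CCC[C@@H](C)[C@]2(C)CC=C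
A8 | alternative 3 | (2S,3R)-2,3-dimethyl-2-(prop-2-en-1-yl)cyclohexan-1-one | O=C1CCC[C@@H](C)[C@]1(C)CC=C
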